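**Retrosynthetic overview**
1. Target ⇐ O-debenzylation of 26. The dihydrobenzofuran C7–O bond of arm A ⇐ acid-triggered closure of the ring A phenol onto a p-hydroxybenzylic boronate (24).
2. Both benzylic C7–O bonds ⇐ one new oxidative step on bis(2,3-diarylpropanol) 22: DDQ gives two quinone methides, and a boronate tethered at C9–OH delivers oxygen to C7 (7S in both arms).
3. Both aryl–C8 bonds ⇐ double auxiliary-controlled Pd α-arylation of dibromide 12 with the enolate equivalent of dihydroferulic imide 18.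
4. Dibromolactone 12 ⇐ trans-alkylation of (S)-β-benzylbutyrolactone 7 (Stobbe condensation, then Rh asymmetric hydrogenation, from 5-bromovanillin) with benzyl bromide 10.
5. Ring order: butyrolactone first, two temporary dioxaborinanes next, dihydrobenzofuran last.

Labels: ring A = aryl ring of the benzyl group on lactone C3 (it becomes the dihydrobenzofuran); ring B = aryl ring of the benzyl group on lactone C4; arm A / arm B = the three-carbon unit on ring A / ring B (C8 bound to the ring, C7 bearing the guaiacyl ring, C9 = CH2O); G = 4-hydroxy-3-methoxyphenyl; ArSi = 3-methoxy-4-(triisopropylsilyloxy)phenyl; Xc = (S)-4-benzyl-2-oxooxazolidin-3-yl.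

Assumption: the facial sense of step 3 (ligand control) is taken by analogy with enamide/itaconate hydrogenation, and that of step 11 (auxiliary control) is presumed; the sense is checked at 7 and 21, and the mirror-image ligand or auxiliary is used if it proves opposite.

**Step 1**
Reactants: 1 5-bromovanillin
Product: 2 4-(benzyloxy)-3-bromo-5-methoxybenzaldehyde
Conditions: BnBr, K2CO3, DMF, 60 °C
Reagents that add atoms: benzyl bromide, BrCc1ccccc1
Why: Williamson etherification of the acidic phenol; the benzyl ether survives every later step and is the only group that must come off last without acid.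

**Step 2**
Reactants: 2 4-(benzyloxy)-3-bromo-5-methoxybenzaldehyde; 3 dimethyl succinate
Product: 4 (E)-4-[4-(benzyloxy)-3-bromo-5-methoxyphenyl]-3-(methoxycarbonyl)but-3-enoic acid
Conditions: NaOMe, MeOH, reflux; then aq. HCl
Reagents that add atoms: none
Why: Stobbe condensation gives the itaconate half-ester with the free acid on the CH2 carbon, the standard entry to β-benzylbutyrolactones.

**Step 3**
Reactants: 4 (E)-4-[4-(benzyloxy)-3-bromo-5-methoxyphenyl]-3-(methoxycarbonyl)but-3-enoic acid
Product: 5 (S)-4-[4-(benzyloxy)-3-bromo-5-methoxyphenyl]-3-(methoxycarbonyl)butanoic acid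
Conditions: [Rh(cod)((R,R)-Et-DuPhos)]BF4 (0.5 mol%), H2 (5 bar), NaOMe (0.1 equiv), MeOH, rt
Reagents that add atoms: none
Why: carboxylate-directed Rh-bisphospholane asymmetric hydrogenation of a Stobbe itaconate sets the future lactone C4 as S (typically ≥95% ee); ArBr and OBn are inert to the homogeneous catalyst.

**Step 4**
Reactants: 5 (S)-4-[4-(benzyloxy)-3-bromo-5-methoxyphenyl]-3-(methoxycarbonyl)butanoic acid
Product: 7 (S)-4-[4-(benzyloxy)-3-bromo-5-methoxybenzyl]dihydrofuran-2(3H)-one, via hydroxy acid salt 6 (not isolated)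
Conditions: KOH (1 equiv), EtOH; CaCl2/NaBH4 [Ca(BH4)2], −10 °C to rt; then 3 M HCl
Reagents that add atoms: none
Why: chemoselective borohydride reduction of the ester in the presence of the carboxylate, then acid lactonisation; the stereocentre is not touched.

**Step 5**
Reactants: 1 5-bromovanillin
Product: 8 3-bromo-5-methoxy-4-(methoxymethoxy)benzaldehyde
Conditions: MOMCl, i-Pr2NEt, CH2Cl2, 0 °C to rt
Reagents that add atoms: chloromethyl methyl ether, COCCl
Why: acetal protection of the ring A phenol with the one group that step 15 can remove selectively by acid.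

**Step 6**
Reactants: 8 3-bromo-5-methoxy-4-(methoxymethoxy)benzaldehyde
Product: 9 [3-bromo-5-methoxy-4-(methoxymethoxy)phenyl]methanol
Conditions: NaBH4, MeOH, 0 °C
Reagents that add atoms: none
Why: routine borohydride reduction of an aryl aldehyde.

**Step 7**
Reactants: 9 [3-bromo-5-methoxy-4-(methoxymethoxy)phenyl]methanol
Product: 10 1-bromo-5-(bromomethyl)-3-methoxy-2-(methoxymethoxy)benzene
Conditions: CBr4, PPh3, CH2Cl2, 0 °C
Reagents that add atoms: carbon tetrabromide, BrC(Br)(Br)Br
Why: Appel bromination is neutral, so the MOM ether survives.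

**Step 8**
Reactants: 7 (S)-4-[4-(benzyloxy)-3-bromo-5-methoxybenzyl]dihydrofuran-2(3H)-one; 10 1-bromo-5-(bromomethyl)-3-methoxy-2-(methoxymethoxy)benzene
Product: 12 (3S,4S)-4-[4-(benzyloxy)-3-bromo-5-methoxybenzyl]-3-[3-bromo-5-methoxy-4-(methoxymethoxy)benzyl]dihydrofuran-2(3H)-one, via lithium enolate 11 (not isolated)
Conditions: LiN(SiMe3)2, THF, −78 °C; then 10, DMPU, −78 to −30 °C
Reagents that add atoms: none
Why: enolate alkylation of a β-benzylbutyrolactone occurs anti to the C4 substituent (the classical trans-dibenzylbutyrolactone synthesis), setting C3 as S; the amide base does not touch ArBr.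

**Step 9**
Reactants: 13 3-(4-hydroxy-3-methoxyphenyl)propanoic acid
Product: 15 3-[3-methoxy-4-(triisopropylsilyloxy)phenyl]propanoic acid, via bis-silyl compound 14 (not isolated)
Conditions: i-Pr3SiCl (2.3 equiv), imidazole, DMF, rt; then THF/H2O/AcOH, rt
Reagents that add atoms: triisopropylsilyl chloride, CC(C)[Si](Cl)(C(C)C)C(C)C
Why: silylation of phenol and acid, then selective hydrolysis of the labile silyl ester; the aryl silyl ether is the only phenol protection here that is removable before step 14 without touching MOM or Bn.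

**Step 10**
Reactants: 15 3-[3-methoxy-4-(triisopropylsilyloxy)phenyl]propanoic acid; 16 (S)-4-benzyloxazolidin-2-one
Product: 18 (S)-4-benzyl-3-{3-[3-methoxy-4-(triisopropylsilyloxy)phenyl]propanoyl}oxazolidin-2-one, via mixed pivalic anhydride 17 (not isolated)
Conditions: t-BuCOCl, Et3N, THF, −20 °C; then 16, LiCl, rt
Reagents that add atoms: none
Why: standard N-acylation of an Evans auxiliary through the mixed anhydride.

**Step 11**
Reactants: 12 (3S,4S)-dibromolactone; 18 imide (3 equiv)
Product: 20 (3S,4S)-lactone 12 in which each Br is replaced by the (S)-configured group CH(CH2ArSi)C(=O)Xc, via silyl ketene aminal 19 (not isolated)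
Conditions: 18, LiN(SiMe3)2, Me3SiCl, THF, −78 to 0 °C (used crude); then 12, Pd(dba)2 (10 mol%), P(t-Bu)3 (20 mol%), ZnF2 (1 equiv), DMF, 70 °C
Reagents that add atoms: none
Why: Pd-catalysed α-arylation of an imide silyl ketene aminal under ZnF2 activation (Hartwig-type enolate arylation); after oxidative addition of ArBr to zerovalent palladium, the aryl group is delivered to the non-chelated silyl Z-enolate under control of the (S)-auxiliary (in the sense opposite to alkylation of a chelated sodium enolate), giving S at both new C8 centres; the near-neutral conditions leave lactone, MOM, Bn and aryl silyl ethers intact.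

**Step 12**
Reactants: 20 bis-imide
Product: 21 (3S,4S)-lactone 12 in which each Br is replaced by the (S)-configured group CH(CH2ArSi)CH2OH
Conditions: NaBH4 (8 equiv), THF/H2O (4:1), 0 °C to rt
Reagents that add atoms: none
Why: NaBH4 in wet THF cleaves N-acyloxazolidinones reductively to primary alcohols without epimerising the α-aryl centre and is much slower towards the hindered γ-lactone; the auxiliary 16 is recovered.

**Step 13**
Reactants: 21 bis-silyl diol
Product: 22 (3S,4S)-lactone 12 in which each Br is replaced by the (S)-configured group CH(CH2G)CH2OH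
Conditions: Bu4NF (2.4 equiv), AcOH (2.4 equiv), THF, 0 °C
Reagents that add atoms: none
Why: buffered fluoride removes only the two aryl silyl ethers, freeing exactly the two guaiacyl phenols that step 14 must oxidise while ring A (MOM) and ring B (Bn) stay masked.

**Step 14**
Reactants: 22 bis-phenol diol
Product: 24 (3S,4S)-lactone 12 in which each Br is replaced by a (4S,5S)-4-(4-hydroxy-3-methoxyphenyl)-2-phenyl-1,3,2-dioxaborinan-5-yl group, via bis(quinone methide) 23 (not isolated)
Conditions: PhB(OH)2 (2.4 equiv), 4 Å MS, CH2Cl2/MeCN, rt, 1 h; DDQ (2.05 equiv), −30 °C; then i-Pr2NEt (0.3 equiv), −30 to 0 °C; filter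
Reagents that add atoms: phenylboronic acid, OB(O)c1ccccc1
Why: Proposed new method: DDQ dehydrogenates each free 4-alkylguaiacol to its p-quinone methide, and the C9 hydroxyl, pre-esterified with PhB(OH)2, delivers a boron-bound hydroxyl to C7 through a six-membered chair transition state in which allylic strain holds H8 in the quinone methide plane and both aryl groups sit equatorial, so both new benzylic C–O bonds form anti to the C8 aryl group (7S,8S, the trans-boronate being also the thermodynamic isomer); the closest known reactions are the amine-promoted oxa-Michael addition of boronic acid hemiesters of hydroxy enones and the DDQ benzylic alkoxylation of 4-alkylphenols, here combined as a tethered 1,6-oxa-addition that replaces a benzylic C–H by a stereodefined C–O bond.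

**Step 15**
Reactants: 24 bis-boronate
Product: 26 O-benzyl target [ring A closed to the (2R,3S)-2-(4-hydroxy-3-methoxyphenyl)-3-(hydroxymethyl)-7-methoxy-2,3-dihydrobenzofuran; arm B the free (1S,2S)-1,3-diol; ring B phenol still benzylated], via monocyclised boronate 25 (not isolated)
Conditions: CF3CO2H (10 equiv), CH2Cl2, 0 °C; then NaHCO3, pinacol, MeOH, rt
Reagents that add atoms: none
Why: acid cleaves the aryl MOM ether and ionises the p-hydroxybenzylic C7–O bond; in arm A the freed ring A phenol closes the five-membered ring (SN1/quinone-methide-type cycloetherification, which gives the trans-dihydrobenzofuran, 7R), while arm B has no free phenol and can only re-close to its trans-boronate; neutral pinacol transesterification then releases the arm B diol.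

**Step 16**
Reactants: 26 O-benzyl target
Product: 27 target CNP0199264.1
Conditions: H2 (1 bar), 10% Pd/C, EtOAc/EtOH, rt, stopped at full conversion
Reagents that add atoms: none
Why: neutral hydrogenolysis of a phenolic benzyl ether, which is faster than cleavage of the dihydrobenzofuran C2–O bond or the benzylic alcohol; no acid is present that could close arm B.

**Compound list**
1 | 5-bromovanillin (3-bromo-4-hydroxy-5-methoxybenzaldehyde) | O=Cc1cc(Br)c(O)c(OC)c1 | starting material
2 | 4-(benzyloxy)-3-bromo-5-methoxybenzaldehyde | O=Cc1cc(Br)c(OCc2ccccc2)c(OC)c1 | intermediate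
3 | dimethyl succinate | COC(=O)CCC(=O)OC | starting material
4 | (E)-4-[4-(benzyloxy)-3-bromo-5-methoxyphenyl]-3-(methoxycarbonyl)but-3-enoic acid | COC(=O)/C(CC(=O)O)=C/c1cc(Br)c(OCc2ccccc2)c(OC)c1 | intermediate
5 | (S)-4-[4-(benzyloxy)-3-bromo-5-methoxyphenyl]-3-(methoxycarbonyl)butanoic acid | COC(=O)[C@H](CC(=O)O)Cc1cc(Br)c(OCc2ccccc2)c(OC)c1 | intermediate
6 | (S)-4-[4-(benzyloxy)-3-bromo-5-methoxyphenyl]-3-(hydroxymethyl)butanoic acid (present as its carboxylate salt, not isolated) | OC[C@H](CC(=O)O)Cc1cc(Br)c(OCc2ccccc2)c(OC)c1 | intermediate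
7 | (S)-4-[4-(benzyloxy)-3-bromo-5-methoxybenzyl]dihydrofuran-2(3H)-one | O=C1C[C@H](Cc2cc(Br)c(OCc3ccccc3)c(OC)c2)CO1 | intermediate
8 | 3-bromo-5-methoxy-4-(methoxymethoxy)benzaldehyde | O=Cc1cc(Br)c(OCOC)c(OC)c1 | intermediate
9 | [3-bromo-5-methoxy-4-(methoxymethoxy)phenyl]methanol | OCc1cc(Br)c(OCOC)c(OC)c1 | intermediate
10 | 1-bromo-5-(bromomethyl)-3-methoxy-2-(methoxymethoxy)benzene | BrCc1cc(Br)c(OCOC)c(OC)c1 | intermediate
11 | lithium enolate of 7 (not isolated) | [Li+].[O-]C1=C[C@H](Cc2cc(Br)c(OCc3ccccc3)c(OC)c2)CO1 | intermediate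
12 | (3S,4S)-4-[4-(benzyloxy)-3-bromo-5-methoxybenzyl]-3-[3-bromo-5-methoxy-4-(methoxymethoxy)benzyl]dihydrofuran-2(3H)-one | COc1cc(C[C@@H]2COC(=O)[C@H]2Cc2cc(Br)c(OCOC)c(OC)c2)cc(Br)c1OCc1ccccc1 | intermediate
13 | 3-(4-hydroxy-3-methoxyphenyl)propanoic acid (dihydroferulic acid) | COc1cc(CCC(=O)O)ccc1O | starting material
14 | triisopropylsilyl 3-[3-methoxy-4-(triisopropylsilyloxy)phenyl]propanoate (not isolated) | COc1cc(CCC(=O)O[Si](C(C)C)(C(C)C)C(C)C)ccc1O[Si](C(C)C)(C(C)C)C(C)C | intermediate
15 | 3-[3-methoxy-4-(triisopropylsilyloxy)phenyl]propanoic acid | COc1cc(CCC(=O)O)ccc1O[Si](C(C)C)(C(C)C)C(C)C | intermediate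
16 | (S)-4-benzyloxazolidin-2-one | O=C1N[C@@H](Cc2ccccc2)CO1 | starting material
17 | mixed anhydride of 15 with pivalic acid (not isolated) | COc1cc(CCC(=O)OC(=O)C(C)(C)C)ccc1O[Si](C(C)C)(C(C)C)C(C)C | intermediate
18 | (S)-4-benzyl-3-{3-[3-methoxy-4-(triisopropylsilyloxy)phenyl]propanoyl}oxazolidin-2-one | COc1cc(CCC(=O)N2C(=O)OC[C@@H]2Cc2ccccc2)ccc1O[Si](C(C)C)(C(C)C)C(C)C | intermediate
19 | (Z)-O-trimethylsilyl ketene N,O-acetal of 18 (not isolated) | COc1cc(C/C=C(\O[Si](C)(C)C)N2C(=O)OC[C@@H]2Cc2ccccc2)ccc1O[Si](C(C)C)(C(C)C)C(C)C | intermediate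
20 | bis-imide: (3S,4S)-lactone core of 12, ring A (4-OMOM) and ring B (4-OBn) each carrying at C5 the (S)-CH(CH2ArSi)C(=O)Xc group | COc1cc(C[C@@H]2COC(=O)[C@H]2Cc3cc([C@H](Cc4ccc(O[Si](C(C)C)(C(C)C)C(C)C)c(OC)c4)C(=O)N5C(=O)OC[C@@H]5Cc6ccccc6)c(OCOC)c(OC)c3)cc([C@H](Cc7ccc(O[Si](C(C)C)(C(C)C)C(C)C)c(OC)c7)C(=O)N8C(=O)OC[C@@H]8Cc9ccccc9)c1OCc1ccccc1 | intermediate
21 | bis-silyl diol: as 20 but each arm is (S)-CH(CH2ArSi)CH2OH | COc1cc(C[C@@H]2COC(=O)[C@H]2Cc3cc([C@H](Cc4ccc(O[Si](C(C)C)(C(C)C)C(C)C)c(OC)c4)CO)c(OCOC)c(OC)c3)cc([C@H](Cc5ccc(O[Si](C(C)C)(C(C)C)C(C)C)c(OC)c5)CO)c1OCc1ccccc1 | intermediate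
22 | bis-phenol diol: as 21 but each arm is (S)-CH(CH2G)CH2OH | COc1cc(C[C@@H]2COC(=O)[C@H]2Cc3cc([C@H](Cc4ccc(O)c(OC)c4)CO)c(OCOC)c(OC)c3)cc([C@H](Cc5ccc(O)c(OC)c5)CO)c1OCc1ccccc1 | intermediate
23 | bis(quinone methide) bis(hemiboronate): each arm is (S)-CH(CH=quinone methide)CH2OB(OH)Ph, exocyclic C=C geometry not defined (not isolated) | COc1cc(C[C@@H]2COC(=O)[C@H]2Cc3cc([C@H](C=C4C=C(OC)C(=O)C=C4)COB(O)c5ccccc5)c(OCOC)c(OC)c3)cc([C@H](C=C6C=C(OC)C(=O)C=C6)COB(O)c7ccccc7)c1OCc1ccccc1 | intermediate
24 | bis-boronate: each arm is a trans-(4S,5S)-4-(4-hydroxy-3-methoxyphenyl)-2-phenyl-1,3,2-dioxaborinan-5-yl group on ring A (4-OMOM) and ring B (4-OBn) | COc1cc(C[C@@H]2COC(=O)[C@H]2Cc3cc([C@H]4COB(c5ccccc5)O[C@@H]4c6ccc(O)c(OC)c6)c(OCOC)c(OC)c3)cc([C@H]7COB(c8ccccc8)O[C@@H]7c9ccc(O)c(OC)c9)c1OCc1ccccc1 | intermediate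
25 | monocyclised boronate: ring A closed to the (2R,3S)-dihydrobenzofuran with its CH2O–B(OH)Ph hemiester, arm B still the (4S,5S)-dioxaborinane, ring B OBn (not isolated) | COc1cc(C[C@@H]2COC(=O)[C@H]2Cc3cc(OC)c4c(c3)[C@@H](COB(O)c5ccccc5)[C@H](c6ccc(O)c(OC)c6)O4)cc([C@H]7COB(c8ccccc8)O[C@@H]7c9ccc(O)c(OC)c9)c1OCc1ccccc1 | intermediate
26 | O-benzyl target: (3S,4S)-lactone, ring A = (2R,3S)-2-G-3-(hydroxymethyl)-7-methoxy-2,3-dihydrobenzofuran-5-yl, ring B = 4-benzyloxy-3-methoxy-5-[(1S,2S)-1,3-dihydroxy-1-G-propan-2-yl]phenyl | COc1cc(C[C@@H]2COC(=O)[C@H]2Cc3cc(OC)c4c(c3)[C@@H](CO)[C@H](c5ccc(O)c(OC)c5)O4)cc([C@@H](CO)[C@H](O)c6ccc(O)c(OC)c6)c1OCc1ccccc1 | intermediate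
27 | CNP0199264.1 | COc1cc([C@@H](O)[C@H](CO)c2cc(C[C@@H]3COC(=O)[C@H]3Cc3cc(OC)c4c(c3)[C@@H](CO)[C@H](c3ccc(O)c(OC)c3)O4)cc(OC)c2O)ccc1O | target

**Totals**
Total step count: 16. Longest linear sequence: 11 (steps 1, 2, 3, 4, 8, 11, 12, 13, 14, 15, 16).

**Three steps most likely to fail**

Step 14 (the proposed new step). Risks are over-oxidation of the benzylic boronates by DDQ, tautomerisation of the quinone methides to stilbenes, and incomplete anti selectivity. The fallback uses known chemistry, sets out from 22 and comes back at 24. Compound 22 is oxidised with DDQ (2.05 equiv) in 1,4-dioxane/H2O at 0 °C, the known undirected benzylic hydroxylation of 4-alkylguaiacols by way of quinone methide hydration. This gives the tetraol with a (1S,2S)-1,3-diol in both arms, F7, together with its C7 epimers. The mixture is condensed with PhB(OH)2 (MgSO4, CH2Cl2) in the presence of camphorsulfonic acid (0.1 equiv). The acid-promoted erythro/threo interconversion of guaiacyl carbinols then lets C7 equilibrate into the diequatorial trans-boronates, which is 24. Residual cis-boronate does not matter in arm A, because step 15 is stereoconvergent there; for arm B it is removed by chromatography after step 15.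

Step 11 (double α-arylation). Two ortho-alkoxy aryl bromides must each couple with a branched enolate, the diastereoselectivity counts twice, and the α-aryl imide can epimerise. The fallback makes the aryl–carbon bond with an unhindered acetate enolate and sets C8 by Evans alkylation instead. It sets out from 12 and comes back at 20. Commercial (S)-3-acetyl-4-benzyloxazolidin-2-one is converted (LiN(SiMe3)2, Me3SiCl) into its silyl ketene aminal F1. Coupling of F1 with 12 under the same Pd(dba)2/P(t-Bu)3/ZnF2 conditions forms no stereocentre and gives the bis(arylacetyl) imide F2. Separately, vanillin is silylated (i-Pr3SiCl, imidazole) to 3-methoxy-4-(triisopropylsilyloxy)benzaldehyde F3, reduced (NaBH4) to the benzyl alcohol F4, and brominated (PBr3, pyridine) to the benzyl bromide F5. Double alkylation of the sodium enolates of F2 (NaN(SiMe3)2, THF, −78 °C) with F5 gives the bis-imide F6 (identical to 20), in which the (S)-auxiliary controls S at both C8 centres.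

Step 15 (acid unmasking and closure). The released methoxymethyl cation can alkylate the electron-rich rings. Arm B could lose stereochemical integrity if its boronate is stripped, or could close by loss of the ring B benzyl group. The fallback moves the closure from the acid (cationic) manifold to a base-mediated one. It sets out from 24 and comes back at 26 through 25. The MOM ether is removed without protic acid by Me3SiOSO2CF3/2,2′-bipyridyl in CH2Cl2 at 0 °C followed by water. This gives the ring A phenol with both boronates intact, F8. Treating F8 with catalytic DBU in CH2Cl2 lets each p-hydroxybenzylic boronate revert to its quinone methide (the reverse of step 14). Arm B can only re-add its tethered boronate, whereas arm A is trapped irreversibly by the ring A phenoxide as the trans-dihydrobenzofuran, giving 25. The pinacol work-up of step 15 then gives 26.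

**Further compounds**
F1 | step 11 | (S)-4-benzyl-3-[1-(trimethylsilyloxy)vinyl]oxazolidin-2-one | C=C(O[Si](C)(C)C)N1C(=O)OC[C@@H]1Cc1ccccc1
F2 | step 11 | bis(arylacetyl) imide: (3S,4S)-lactone core of 12 with each Br replaced by CH2C(=O)-[(S)-4-benzyl-2-oxooxazolidin-3-yl] | COc1cc(C[C@@H]2COC(=O)[C@H]2Cc3cc(CC(=O)N4C(=O)OC[C@@H]4Cc5ccccc5)c(OCOC)c(OC)c3)cc(CC(=O)N6C(=O)OC[C@@H]6Cc7ccccc7)c1OCc1ccccc1
F3 | step 11 | 3-methoxy-4-(triisopropylsilyloxy)benzaldehyde | COc1cc(C=O)ccc1O[Si](C(C)C)(C(C)C)C(C)C
F4 | step 11 | [3-methoxy-4-(triisopropylsilyloxy)phenyl]methanol | COc1cc(CO)ccc1O[Si](C(C)C)(C(C)C)C(C)C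
F5 | step 11 | [4-(bromomethyl)-2-methoxyphenoxy]triisopropylsilane | COc1cc(CBr)ccc1O[Si](C(C)C)(C(C)C)C(C)C
F6 | step 11 | bis-imide from alkylation of F2, identical to 20 (C8 S in both arms) | COc1cc(C[C@@H]2COC(=O)[C@H]2Cc3cc([C@H](Cc4ccc(O[Si](C(C)C)(C(C)C)C(C)C)c(OC)c4)C(=O)N5C(=O)OC[C@@H]5Cc6ccccc6)c(OCOC)c(OC)c3)cc([C@H](Cc7ccc(O[Si](C(C)C)(C(C)C)C(C)C)c(OC)c7)C(=O)N8C(=O)OC[C@@H]8Cc9ccccc9)c1OCc1ccccc1
F7 | step 14 | tetraol: (3S,4S)-lactone core of 12 with each Br replaced by the (1S,2S)-1,3-dihydroxy-1-(4-hydroxy-3-methoxyphenyl)propan-2-yl group | COc1cc(C[C@@H]2COC(=O)[C@H]2Cc3cc([C@@H](CO)[C@H](O)c4ccc(O)c(OC)c4)c(OCOC)c(OC)c3)cc([C@@H](CO)[C@H](O)c5ccc(O)c(OC)c5)c1OCc1ccccc1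
F8 | step 15 | ring A phenol of 24 (MOM removed, both (4S,5S)-boronates intact, ring B OBn) | COc1cc(C[C@@H]2COC(=O)[C@H]2Cc3cc([C@H]4COB(c5ccccc5)O[C@@H]4c6ccc(O)c(OC)c6)c(O)c(OC)c3)cc([C@H]7COB(c8ccccc8)O[C@@H]7c9ccc(O)c(OC)c9)c1OCc1ccccc1
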